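The eudesmane is cut in ring B at C5–C6 and C9–C10. Ring B holds a trans pair, 5α-H and 10β-CH3, and its C8 ketone sits para to C5. This is the pattern of a [4+2] adduct of a 2-silyloxybutadiene with an (E)-β,β-disubstituted enal, the aldehyde carbon of which ends up as C4. One catalytic enantioselective cycloaddition thus closes ring B, sets C5 and the quaternary C10, and delivers C8 as a regiodefined masked ketone. Its precursors are (2E)-3-methylhepta-2,6-dienal 6 and 2-(triisopropylsilyloxy)buta-1,3-diene 8. Ring A is then closed by metathesis, all further oxygen enters from the α face, and enantiopure epoxyangelic acid is attached last.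

Key step: step 5

Assumption: eudesmane numbering is used (C3 ester carbinol, C4 tertiary carbinol, C5 ring-fusion CH, C7 ketol carbon, C8 ketone, C10 quaternary carbon, C11 side-chain carbinol), α is the face opposite the C10 methyl, the target is (3R,4S,5R,7S,10R,2'S,3'S), and the sense of induction in step 5 is taken from the formyl C–H···O binding model of oxazaborolidinium catalysis.

Step 1
Reactants: 1 hex-5-en-2-one; 2 triethyl phosphonoacetate
Product: 4 ethyl (2E)-3-methylhepta-2,6-dienoate, via sodium phosphonate carbanion 3 (not isolated)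
Conditions: NaH, THF, 0 °C → rt; (E)/(Z) separation on SiO2
Reagents that add atoms: sodium hydride [Na+].[H-] (sodium kept only in intermediate 3)
Why: The Horner–Wadsworth–Emmons olefination of a methyl ketone with a stabilised phosphonate carbanion is reliable and should favour the (E)-enoate, in which the ester lies anti to the larger butenyl chain, and chromatographic removal of the (Z)-isomer secures the alkene geometry that later encodes the C5/C10 relationship.

Step 2
Reactants: 4 ethyl (2E)-3-methylhepta-2,6-dienoate
Product: 5 (2E)-3-methylhepta-2,6-dien-1-ol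
Conditions: DIBAL-H (2.2 equiv), CH2Cl2, −78 °C
Reagents that add atoms: none
Why: DIBAL-H performs a clean 1,2-reduction of the enoate to the allylic alcohol at low temperature and touches neither alkene nor the double-bond geometry.

Step 3
Reactants: 5 (2E)-3-methylhepta-2,6-dien-1-ol
Product: 6 (2E)-3-methylhepta-2,6-dienal
Conditions: activated MnO2, CH2Cl2, rt
Reagents that add atoms: none
Why: Activated MnO2 oxidises only the allylic alcohol, stops at the aldehyde and works under neutral heterogeneous conditions that do not isomerise the (E)-alkene.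

Step 4
Reactants: 7 methyl vinyl ketone
Product: 8 2-(triisopropylsilyloxy)buta-1,3-diene
Conditions: TIPSOTf, Et3N, Et2O, 0 °C → rt
Reagents that add atoms: triisopropylsilyl triflate CC(C)[Si](OS(=O)(=O)C(F)(F)F)(C(C)C)C(C)C
Why: Soft enolisation and O-silylation of the enone with a silyl triflate and a tertiary amine gives the cross-conjugated 2-silyloxydiene, and the bulky TIPS group makes it survive the strong Lewis acid of step 5.

Step 5
Reactants: 6 (2E)-3-methylhepta-2,6-dienal; 8 2-(triisopropylsilyloxy)buta-1,3-diene
Product: 9 (1R,6R)-6-(but-3-en-1-yl)-6-methyl-4-(triisopropylsilyloxy)cyclohex-3-ene-1-carbaldehyde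
Conditions: oxazaborolidine from (S)-α,α-diphenylprolinol and o-tolylboroxine (20 mol %), AlBr3 (16 mol %), 8 (3 equiv), CH2Cl2 (concentrated), −40 → −20 °C; Et3N quench
Reagents that add atoms: none
Why: Proposed new method: the AlBr3-activated (S)-oxazaborolidine binds the formyl oxygen of s-trans 6 (B–O coordination reinforced by a formyl C–H···O contact), lowers the enal LUMO and lets 8 add in a concerted but asynchronous suprafacial [4+2] cycloaddition in which C9–C10 bonding runs ahead of C5–C6 bonding. The closest known reaction types are oxazaborolidinium-catalysed enantioselective Diels–Alder additions of 2-silyloxydienes to α-substituted or β-monosubstituted enals and aluminium-halide-promoted additions of such dienes to β,β-disubstituted enones; an acyclic β,β-disubstituted enal has not been shown in the catalytic asymmetric manifold, and its low dienophilicity is the risk. Ring B closes by intermolecular [4+2] annulation, two σ-bonds at once, leaving C7=C8 as the TIPS enol ether. The C5/C10 relative configuration is copied from the (E)-geometry of 6, in which formyl and methyl are cis, so that C4 ends cis to the C10 methyl and trans to the butenyl chain, and since both diene termini are CH2 the endo/exo question creates no further isomer. Absolute configuration at both centres comes from the catalyst: the aryl group on the carbinol carbon of the (S)-prolinol backbone covers the C2-Si/C3-Re face, the diene enters at the C2-Re/C3-Si face and (1R,6R)-9 should result. The step needs para regioselectivity, secured by the 2-silyloxy donor that puts the largest HOMO coefficient on the adjacent CH2 (which pairs with the β-carbon, C10), and chemoselectivity for cycloaddition over Mukaiyama aldol attack at the formyl carbon and over the isolated vinyl group, secured by the bulky TIPS group that retards silyl transfer and by the fact that only the conjugated alkene is activated.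

Step 6
Reactants: 9 (1R,6R)-6-(but-3-en-1-yl)-6-methyl-4-(triisopropylsilyloxy)cyclohex-3-ene-1-carbaldehyde
Product: 10 1-[(1R,6R)-6-(but-3-en-1-yl)-6-methyl-4-(triisopropylsilyloxy)cyclohex-3-en-1-yl]ethan-1-ol (both carbinol epimers)
Conditions: MeMgBr, Et2O, −78 °C
Reagents that add atoms: methylmagnesium bromide C[Mg]Br
Why: Grignard 1,2-addition to the aldehyde is fast at −78 °C whereas the TIPS enol ether, which serves as the mask of the C8 ketone, is inert, and the new carbinol centre (C4) may form as a mixture because step 7 erases it.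

Step 7
Reactants: 10 1-[(1R,6R)-6-(but-3-en-1-yl)-6-methyl-4-(triisopropylsilyloxy)cyclohex-3-en-1-yl]ethan-1-ol
Product: 11 1-[(1R,6R)-6-(but-3-en-1-yl)-6-methyl-4-(triisopropylsilyloxy)cyclohex-3-en-1-yl]ethan-1-one
Conditions: Dess–Martin periodinane, NaHCO3, CH2Cl2, 0 °C → rt
Reagents that add atoms: none
Why: Bicarbonate-buffered Dess–Martin oxidation converges both carbinol epimers on one methyl ketone under non-basic conditions, so that the enolisable C5 centre and the acid-sensitive enol ether are kept.

Step 8
Reactants: 11 1-[(1R,6R)-6-(but-3-en-1-yl)-6-methyl-4-(triisopropylsilyloxy)cyclohex-3-en-1-yl]ethan-1-one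
Product: 12 {[(4S,5R)-5-(but-3-en-1-yl)-5-methyl-4-(prop-1-en-2-yl)cyclohex-1-en-1-yl]oxy}triisopropylsilane
Conditions: Cp2TiMe2, toluene, 70 °C, dark
Reagents that add atoms: dimethyltitanocene C[Ti](C)(C1C=CC=C1)C1C=CC=C1
Why: Petasis methylenation through thermally generated Cp2Ti=CH2 olefinates hindered enolisable ketones without base, which avoids the C5 epimerisation that a phosphorus ylide could cause, and silyl enol ethers are not attacked.

Step 9
Reactants: 12 {[(4S,5R)-5-(but-3-en-1-yl)-5-methyl-4-(prop-1-en-2-yl)cyclohex-1-en-1-yl]oxy}triisopropylsilane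
Product: 13 {[(4aR,8aR)-5,8a-dimethyl-1,4,4a,7,8,8a-hexahydronaphthalen-2-yl]oxy}triisopropylsilane (trans-fused)
Conditions: Grubbs second-generation catalyst (5 mol %), CH2Cl2 (dilute), 40 °C
Reagents that add atoms: none
Why: Ring-closing metathesis of the monosubstituted with the 1,1-disubstituted alkene closes six-membered ring A as the trisubstituted C3=C4 alkene with loss of ethene, the two tethers being trans on ring B so that only the trans-decalin can result, while the hindered electron-rich enol ether stays out of the catalytic cycle.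

Step 10
Reactants: 13 {[(4aR,8aR)-5,8a-dimethyl-1,4,4a,7,8,8a-hexahydronaphthalen-2-yl]oxy}triisopropylsilane
Product: 14 (4aR,8aR)-5,8a-dimethyl-3,4,4a,7,8,8a-hexahydronaphthalen-2(1H)-one
Conditions: TBAF, AcOH, THF, 0 °C
Reagents that add atoms: none
Why: Fluoride cleaves the Si–O bond and acetic acid protonates the enolate at once, so the C8 ketone is released under nearly neutral conditions and no stereocentre is at risk because C5 is no longer α to a carbonyl group.

Step 11
Reactants: 14 (4aR,8aR)-5,8a-dimethyl-3,4,4a,7,8,8a-hexahydronaphthalen-2(1H)-one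
Product: 16 (3R,4aR,8aR)-3-(2-hydroxypropan-2-yl)-5,8a-dimethyl-3,4,4a,7,8,8a-hexahydronaphthalen-2(1H)-one (11-hydroxyeudesm-3-en-8-one), via lithium enolate 15 (not isolated)
Conditions: LDA, THF, −78 °C; ZnCl2; acetone, −78 → −40 °C
Reagents that add atoms: acetone CC(C)=O; lithium diisopropylamide [Li+].CC(C)[N-]C(C)C (lithium kept only in intermediate 15)
Why: In this directed aldol addition LDA removes the less hindered C7 proton rather than a C9 proton next to the quaternary C10, zinc chloride holds the aldolate as a chelate so that the addition to acetone is not reversed, and the C7 configuration (side chain expected equatorial) is irrelevant because step 12 destroys it.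

Step 12
Reactants: 16 11-hydroxyeudesm-3-en-8-one
Product: 18 (4aR,8aR)-5,8a-dimethyl-3-(propan-2-ylidene)-3,4,4a,7,8,8a-hexahydronaphthalen-2(1H)-one (eudesma-3,7(11)-dien-8-one), via tertiary mesylate 17 (not isolated)
Conditions: MsCl, Et3N, CH2Cl2, 0 °C; then DBU, rt
Reagents that add atoms: methanesulfonyl chloride CS(=O)(=O)Cl (atoms kept only in intermediate 17)
Why: Sulfene-type mesylation of the tertiary alcohol followed by E1cB elimination through the C7 enolate gives only the conjugated tetrasubstituted enone and uses no acid that could move the C3=C4 alkene.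

Step 13
Reactants: 18 eudesma-3,7(11)-dien-8-one
Product: 19 (5R,7S,10R)-7α,11-epoxyeudesm-3-en-8-one
Conditions: 30% H2O2, aq NaOH, MeOH, 0 °C → rt
Reagents that add atoms: hydrogen peroxide OO
Why: Weitz–Scheffer epoxidation, well known for isopropylidene cyclohexanones such as pulegone, attacks only the electron-poor alkene, and after hydroperoxide addition to C11 the C7=C8 enolate of the rigid trans-decalin closes on oxygen along the axial, chair-like trajectory on the α face, where only H-5 and H-9 are syn-axial, which sets C7 with O α and C11 equatorial.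

Step 14
Reactants: 19 7α,11-epoxyeudesm-3-en-8-one
Product: 20 (3S,4aR,8aR)-3-hydroxy-3-(2-hydroxypropan-2-yl)-5,8a-dimethyl-3,4,4a,7,8,8a-hexahydronaphthalen-2(1H)-one (7α,11-dihydroxyeudesm-3-en-8-one)
Conditions: HClO4 (cat.), THF–H2O, 0 °C → rt
Reagents that add atoms: water O
Why: Acid-catalysed epoxide hydrolysis opens the protonated oxirane at the tertiary carbon C11, which carries positive charge far better than the acyl-substituted C7 (the behaviour known for mesityl oxide epoxide), so water enters at the non-stereogenic C11, the C7–O bond and its configuration stay untouched, and the dilute acid spares the trisubstituted alkene.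

Step 15
Reactants: 20 7α,11-dihydroxyeudesm-3-en-8-one
Product: 21 (3S,4aR,5S,6R,8aR)-3,5,6-trihydroxy-3-(2-hydroxypropan-2-yl)-5,8a-dimethyloctahydronaphthalen-2(1H)-one (3α,4α,7α,11-tetrahydroxyeudesman-8-one)
Conditions: OsO4 (cat.), NMO, acetone–H2O, rt
Reagents that add atoms: osmium tetroxide O=[Os](=O)(=O)=O (catalytic oxygen carrier); N-methylmorpholine N-oxide C[N+]1([O-])CCOCC1; water O
Why: Upjohn dihydroxylation adds both oxygens syn to the only alkene from the α face, because the axial 10β-methyl group is 1,3-related to C4 and blocks the β face, which sets the axial 3α- and the equatorial 4α-hydroxyl in one step.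

Step 16
Reactants: 22 angelic acid
Product: 23 (2Z)-2-methylbut-2-en-1-ol
Conditions: LiAlH4, Et2O, 0 °C
Reagents that add atoms: none
Why: LiAlH4 reduces the carboxylic acid to the primary allylic alcohol without conjugate reduction or Z/E isomerisation of the alkyl-substituted alkene.

Step 17
Reactants: 23 (2Z)-2-methylbut-2-en-1-ol
Product: 24 [(2R,3S)-2,3-dimethyloxiran-2-yl]methanol
Conditions: Ti(OiPr)4 (cat.), D-(−)-diethyl tartrate (cat.), t-BuOOH, 4 Å MS, CH2Cl2, −20 °C
Reagents that add atoms: tert-butyl hydroperoxide CC(C)(C)OO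
Why: In the Katsuki–Sharpless asymmetric epoxidation the allylic alkoxide binds to the titanium tartrate complex, D-(−)-DET directs the peroxide oxygen to the face that gives the (2R,3S)-epoxide (the mirror image of the sense in which L-(+)-DET converts nerol-type (Z)-allylic alcohols into (2S,3R)-epoxides), and syn transfer keeps CH2OH and the C3 methyl cis, so both side-chain stereocentres are set by the reagent instead of arising as a racemate from direct epoxidation of 22.

Step 18
Reactants: 24 [(2R,3S)-2,3-dimethyloxiran-2-yl]methanol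
Product: 25 (2S,3S)-2,3-dimethyloxirane-2-carboxylic acid (epoxyangelic acid)
Conditions: RuCl3 (cat.), NaIO4, MeCN–EtOAc–H2O, 0 °C → rt
Reagents that add atoms: sodium periodate [Na+].[O-]I(=O)(=O)=O (terminal oxidant through RuO4); water O (aldehyde hydrate)
Why: Catalytic RuO4 with periodate oxidises the primary alcohol through the aldehyde hydrate to the acid without opening the oxirane, and the C2 descriptor changes from R to S only because the CIP ranking of the oxidised carbon rises.

Step 19
Reactants: 25 (2S,3S)-2,3-dimethyloxirane-2-carboxylic acid; 21 3α,4α,7α,11-tetrahydroxyeudesman-8-one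
Product: 27 (1S,2R,4aR,7S,8aR)-1,7-dihydroxy-7-(2-hydroxypropan-2-yl)-1,4a-dimethyl-6-oxodecahydronaphthalen-2-yl (2S,3S)-2,3-dimethyloxirane-2-carboxylate (target), via mixed anhydride 26 (not isolated)
Conditions: 2,4,6-Cl3C6H2COCl, Et3N, toluene, rt; then 21, DMAP, toluene–THF, rt
Reagents that add atoms: 2,4,6-trichlorobenzoyl chloride O=C(Cl)c1c(Cl)cc(Cl)cc1Cl (atoms kept only in intermediate 26)
Why: Yamaguchi esterification delivers the hindered acyl group through its DMAP-activated mixed anhydride to the only secondary hydroxyl (C3), the three tertiary hydroxyls at C4, C7 and C11 being far slower, no stereocentre is touched, and any minor diastereomer that stems from incomplete enantiopurity of 25 can be removed by chromatography.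

Compound list
1 | hex-5-en-2-one | CC(=O)CCC=C | starting material
2 | triethyl phosphonoacetate | CCOC(=O)CP(=O)(OCC)OCC | starting material
3 | sodium salt (carbanion) of triethyl phosphonoacetate | CCOC(=O)[CH-]P(=O)(OCC)OCC.[Na+] | intermediate
4 | ethyl (2E)-3-methylhepta-2,6-dienoate | CCOC(=O)/C=C(\C)CCC=C | intermediate
5 | (2E)-3-methylhepta-2,6-dien-1-ol | OC/C=C(\C)CCC=C | intermediate
6 | (2E)-3-methylhepta-2,6-dienal | O=C/C=C(\C)CCC=C | intermediate
7 | methyl vinyl ketone | CC(=O)C=C | starting material
8 | 2-(triisopropylsilyloxy)buta-1,3-diene | C=CC(=C)O[Si](C(C)C)(C(C)C)C(C)C | intermediate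
9 | (1R,6R)-6-(but-3-en-1-yl)-6-methyl-4-(triisopropylsilyloxy)cyclohex-3-ene-1-carbaldehyde | O=C[C@@H]1CC=C(O[Si](C(C)C)(C(C)C)C(C)C)C[C@@]1(C)CCC=C | intermediate
10 | 1-[(1R,6R)-6-(but-3-en-1-yl)-6-methyl-4-(triisopropylsilyloxy)cyclohex-3-en-1-yl]ethan-1-ol, carbinol epimers | CC(O)[C@@H]1CC=C(O[Si](C(C)C)(C(C)C)C(C)C)C[C@@]1(C)CCC=C | intermediate
11 | 1-[(1R,6R)-6-(but-3-en-1-yl)-6-methyl-4-(triisopropylsilyloxy)cyclohex-3-en-1-yl]ethan-1-one | CC(=O)[C@@H]1CC=C(O[Si](C(C)C)(C(C)C)C(C)C)C[C@@]1(C)CCC=C | intermediate
12 | {[(4S,5R)-5-(but-3-en-1-yl)-5-methyl-4-(prop-1-en-2-yl)cyclohex-1-en-1-yl]oxy}triisopropylsilane | CC(=C)[C@@H]1CC=C(O[Si](C(C)C)(C(C)C)C(C)C)C[C@@]1(C)CCC=C | intermediate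
13 | {[(4aR,8aR)-5,8a-dimethyl-1,4,4a,7,8,8a-hexahydronaphthalen-2-yl]oxy}triisopropylsilane | CC1=CCC[C@]2(C)CC(O[Si](C(C)C)(C(C)C)C(C)C)=CC[C@@H]12 | intermediate
14 | (4aR,8aR)-5,8a-dimethyl-3,4,4a,7,8,8a-hexahydronaphthalen-2(1H)-one | CC1=CCC[C@]2(C)CC(=O)CC[C@@H]12 | intermediate
15 | lithium C7=C8 enolate of 14 | CC1=CCC[C@]2(C)CC([O-])=CC[C@@H]12.[Li+] | intermediate
16 | (3R,4aR,8aR)-3-(2-hydroxypropan-2-yl)-5,8a-dimethyl-3,4,4a,7,8,8a-hexahydronaphthalen-2(1H)-one | CC1=CCC[C@]2(C)CC(=O)[C@@H](C(C)(C)O)C[C@@H]12 | intermediate
17 | C11 methanesulfonate of 16 | CC1=CCC[C@]2(C)CC(=O)[C@@H](C(C)(C)OS(C)(=O)=O)C[C@@H]12 | intermediate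
18 | (4aR,8aR)-5,8a-dimethyl-3-(propan-2-ylidene)-3,4,4a,7,8,8a-hexahydronaphthalen-2(1H)-one | CC1=CCC[C@]2(C)CC(=O)C(=C(C)C)C[C@@H]12 | intermediate
19 | (5R,7S,10R)-7α,11-epoxyeudesm-3-en-8-one | CC1=CCC[C@]2(C)CC(=O)[C@@]3(C(C)(C)O3)C[C@@H]12 | intermediate
20 | (3S,4aR,8aR)-3-hydroxy-3-(2-hydroxypropan-2-yl)-5,8a-dimethyl-3,4,4a,7,8,8a-hexahydronaphthalen-2(1H)-one | CC1=CCC[C@]2(C)CC(=O)[C@@](O)(C(C)(C)O)C[C@@H]12 | intermediate
21 | (3S,4aR,5S,6R,8aR)-3,5,6-trihydroxy-3-(2-hydroxypropan-2-yl)-5,8a-dimethyloctahydronaphthalen-2(1H)-one | O[C@@H]1CC[C@]2(C)CC(=O)[C@@](O)(C(C)(C)O)C[C@H]2[C@]1(C)O | intermediate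
22 | angelic acid, (2Z)-2-methylbut-2-enoic acid | C/C=C(/C)C(=O)O | starting material
23 | (2Z)-2-methylbut-2-en-1-ol | C/C=C(/C)CO | intermediate
24 | [(2R,3S)-2,3-dimethyloxiran-2-yl]methanol | C[C@@H]1O[C@]1(C)CO | intermediate
25 | (2S,3S)-2,3-dimethyloxirane-2-carboxylic acid | C[C@@H]1O[C@]1(C)C(=O)O | intermediate
26 | (2S,3S)-2,3-dimethyloxirane-2-carboxylic 2,4,6-trichlorobenzoic anhydride | C[C@@H]1O[C@]1(C)C(=O)OC(=O)c1c(Cl)cc(Cl)cc1Cl | intermediate
27 | (1S,2R,4aR,7S,8aR)-1,7-dihydroxy-7-(2-hydroxypropan-2-yl)-1,4a-dimethyl-6-oxodecahydronaphthalen-2-yl (2S,3S)-2,3-dimethyloxirane-2-carboxylate | C[C@@H]1O[C@]1(C)C(=O)O[C@@H]1CC[C@]2(C)CC(=O)[C@@](O)(C(C)(C)O)C[C@H]2[C@]1(C)O | target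

Total step count: 19. Longest linear sequence: 15 (steps 1–3, 5–15 and 19). Steps 4 and 16–18 are side branches.

Steps most likely to fail

1. Step 5 (Proposed new method).
- What may go wrong: the β,β-disubstituted enal may be too poor a dienophile for the chiral cation. Diene oligomerisation, 1,2-attack of the enol ether on the formyl carbon, or loss of alkene geometry through a stepwise Michael pathway could then outrun cycloaddition. Facial bias could also erode at the temperature that turnover needs.
- Fallback (known chemistry): it sets out from 6. Addition of MeMgBr gives (3E)-4-methylocta-3,7-dien-2-ol F1, and MnO2 oxidation gives (3E)-4-methylocta-3,7-dien-2-one F2. F2 is combined with 8 under the mixed AlBr3/AlMe3 Lewis acid that is established for hindered pairs of 2-silyloxydienes and β,β-disubstituted enones.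
- This delivers the methyl ketone as a racemate, that is 11 together with its mirror image ent-11 F3. The two are parted by preparative chromatography on a chiral stationary phase.
- The route is re-entered at 11, and steps 6 and 7 are skipped.

2. Step 14.
- What may go wrong: the developing C11 cation may be diverted by a 1,2-acyl shift (ring enlargement to a 1,3-diketone) or by proton loss to an isopropenyl carbinol before water captures it.
- Fallback: it sets out from 18 and leaves out steps 13 and 14. Upjohn dihydroxylation first consumes the electron-rich C3=C4 alkene from the α face and gives 3α,4α-dihydroxyeudesm-7(11)-en-8-one F4.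
- A second, slower concerted osmylation of the tetrasubstituted enone follows (OsO4, NMO, citric acid, aq t-BuOH, warm). It should add both oxygens to the α face, because only that approach lets C11 swing into the equatorial position.
- The route is re-entered at 21.

3. Step 19.
- What may go wrong: acyl transfer to the axial C3 hydroxyl next to the fully substituted C4 may be slow. Acylation of tertiary hydroxyls, opening of the oxirane by chloride, or poor solubility of the tetraol could then compete.
- Fallback: it sets out from 19 and uses the 7α,11-epoxide as a mask for two of the tertiary hydroxyls. Upjohn dihydroxylation gives 7α,11-epoxy-3α,4α-dihydroxyeudesman-8-one F5, a less polar diol with a single tertiary competitor. F5 tolerates excess 26 and DMAP and gives the 3-O-epoxyangelate F6.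
- Dilute HClO4 in aqueous THF then opens only the 7α,11-epoxide. Its C11 is tertiary and ionises readily, whereas the side-chain oxirane offers only a secondary or an acyl-deactivated carbon.
- The route is re-entered at 27.

Further compounds
F1 | step 5 | (3E)-4-methylocta-3,7-dien-2-ol | CC(O)/C=C(\C)CCC=C
F2 | step 5 | (3E)-4-methylocta-3,7-dien-2-one | CC(=O)/C=C(\C)CCC=C
F3 | step 5 | 1-[(1S,6S)-6-(but-3-en-1-yl)-6-methyl-4-(triisopropylsilyloxy)cyclohex-3-en-1-yl]ethan-1-one (ent-11) | CC(=O)[C@H]1CC=C(O[Si](C(C)C)(C(C)C)C(C)C)C[C@]1(C)CCC=C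
F4 | step 14 | 3α,4α-dihydroxyeudesm-7(11)-en-8-one | O[C@@H]1CC[C@]2(C)CC(=O)C(=C(C)C)C[C@H]2[C@]1(C)O
F5 | step 19 | 7α,11-epoxy-3α,4α-dihydroxyeudesman-8-one | O[C@@H]1CC[C@]2(C)CC(=O)[C@@]3(C(C)(C)O3)C[C@H]2[C@]1(C)O
F6 | step 19 | 7α,11-epoxy-4α-hydroxy-8-oxoeudesman-3α-yl (2S,3S)-2,3-dimethyloxirane-2-carboxylate | C[C@@H]1O[C@]1(C)C(=O)O[C@@H]1CC[C@]2(C)CC(=O)[C@@]3(C(C)(C)O3)C[C@H]2[C@]1(C)O
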